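**Plan**

1. Retrosynthesis (azulene numbering of the core: C3 methyl, C3a–H, C5 carbinol side chain, C6–O, C8=C8a): cut the aryl–CH= bond of the ferulate to give acrylate 19 and 4-iodo-2-methoxyphenol; then the ester C–O bond; then the tetrasubstituted C8=C8a alkene to give 1,7-diketone 16; then the C4–C5 bond to give β-hydroxy ester 3 and allylic bromide 8.
2. Forward: the five-membered ring comes first, from (S)-citronellal by methylenation and ring-closing metathesis. The chain is attached by Fráter–Seebach alkylation, and the two ketones are unveiled by Wacker oxidation and hydroboration/oxidation. The seven-membered ring is closed last on carbon by McMurry coupling, followed by acrylation and arylation.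
3. Stereochemistry: C6 comes from ethyl (R)-4-chloro-3-hydroxybutanoate; C5 from the anti-selective Fráter–Seebach alkylation; the C3 methyl from (S)-citronellal; C3a from hydroboration anti to that methyl.
4. Feature that makes the key step possible: the terminal =CH2 of the acrylate on O–C6 is the only unhindered, electron-poor alkene (the ring alkene C8=C8a is tetrasubstituted), and it meets the C4–I bond para to the phenol OH of the guaiacol ring.

Key step: step 16

Assumption: the carbinol centre formed from the methyl ketone in step 11 is not controlled and is left undefined in 14 and 15, because step 12 removes it.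

**Step 1**
Reactants: 1 ethyl (3R)-4-chloro-3-hydroxybutanoate
Product: 2 ethyl 2-[(2R)-oxiran-2-yl]acetate
Conditions: Ag2O, MeCN, 60 °C
Reagents that add atoms: none
Why: Silver-assisted intramolecular Williamson etherification (3-exo-tet SN2 of the hydroxyl on the CH2Cl carbon) should close the oxirane without base-induced elimination to the 4-hydroxycrotonate; the C–O bond at the stereocentre is not broken, so the configuration is retained.

**Step 2**
Reactants: 2 ethyl 2-[(2R)-oxiran-2-yl]acetate
Product: 3 ethyl (3S)-3-hydroxyhex-5-enoate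
Conditions: CH2=CHMgBr, CuI (10 mol %), THF, −40 → −20 °C; NH4Cl
Reagents that add atoms: vinylmagnesium bromide, C=C[Mg]Br
Why: Copper-catalysed SN2 opening of the terminal epoxide at its CH2 carbon, with the ester spared at low temperature; the carbinol centre is untouched and its descriptor changes from R to S only through the priority switch.

**Step 3**
Reactants: 4 (3S)-3,7-dimethyloct-6-enal [(S)-citronellal]
Product: 5 (3S)-3,7-dimethyl-2-methylideneoct-6-enal
Conditions: 37 % aq. CH2O, pyrrolidine (10 mol %), EtCO2H (10 mol %), i-PrOH, 45 °C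
Reagents that add atoms: formaldehyde, C=O
Why: Amine-catalysed α-methylenation (enamine Mannich addition to formaldehyde, then elimination of the amine) should install the 1,1-disubstituted alkene; the C3 stereocentre is not part of the enamine and should be retained.

**Step 4**
Reactants: 5 (3S)-3,7-dimethyl-2-methylideneoct-6-enal
Product: 6 (5S)-5-methylcyclopent-1-ene-1-carbaldehyde
Conditions: Grubbs II (2 mol %), CH2Cl2, 40 °C
Reagents that add atoms: none
Why: Ring-closing metathesis between the α-methylene alkene and the prenyl-type alkene should close the cyclopentene with loss of 2-methylpropene; the stereocentre is untouched.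

**Step 5**
Reactants: 6 (5S)-5-methylcyclopent-1-ene-1-carbaldehyde
Product: 7 [(5S)-5-methylcyclopent-1-en-1-yl]methanol
Conditions: NaBH4, CeCl3·7H2O, MeOH, 0 °C
Reagents that add atoms: none
Why: Luche 1,2-reduction of the enal should give the allylic alcohol without conjugate reduction.

**Step 6**
Reactants: 7 [(5S)-5-methylcyclopent-1-en-1-yl]methanol
Product: 8 (5S)-1-(bromomethyl)-5-methylcyclopent-1-ene
Conditions: PBr3, Et2O, −10 °C
Reagents that add atoms: phosphorus tribromide, BrP(Br)Br
Why: SN2 displacement of the activated primary allylic alcohol by bromide; the primary bromide next to the trisubstituted alkene is also the thermodynamically favoured allylic isomer.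

**Step 7**
Reactants: 3 ethyl (3S)-3-hydroxyhex-5-enoate; 8 (5S)-1-(bromomethyl)-5-methylcyclopent-1-ene
Product: 10 ethyl (2S,3S)-3-hydroxy-2-{[(5S)-5-methylcyclopent-1-en-1-yl]methyl}hex-5-enoate, via dilithium alkoxide–enolate of the hydroxy ester 9 (not isolated)
Conditions: LDA (2.2 equiv), THF, −78 → −20 °C; then 8, DMPU, −78 → −10 °C; NH4Cl
Reagents that add atoms: none
Why: Fráter–Seebach alkylation: the lithium-chelated alkoxide–enolate is alkylated by the primary allylic bromide (SN2) on the face opposite the C3 substituent, which should set the new centre 2,3-anti (2S).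

**Step 8**
Reactants: 10 ethyl (2S,3S)-3-hydroxy-2-{[(5S)-5-methylcyclopent-1-en-1-yl]methyl}hex-5-enoate
Product: 11 (3S,4S)-2-methyl-3-{[(5S)-5-methylcyclopent-1-en-1-yl]methyl}hept-6-ene-2,4-diol
Conditions: MeMgBr (5 equiv), THF, 0 °C → rt; NH4Cl
Reagents that add atoms: methylmagnesium bromide, C[Mg]Br
Why: Double Grignard addition to the ester should give the dimethyl carbinol; the magnesium β-alkoxide disfavours enolisation, so the α-centre should not epimerise.

**Step 9**
Reactants: 11 (3S,4S)-2-methyl-3-{[(5S)-5-methylcyclopent-1-en-1-yl]methyl}hept-6-ene-2,4-diol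
Product: 12 (5S,6S)-2,2,4,4-tetramethyl-5-{[(5S)-5-methylcyclopent-1-en-1-yl]methyl}-6-(prop-2-en-1-yl)-1,3-dioxane
Conditions: Me2C(OMe)2, PPTS (cat.), CH2Cl2, rt
Reagents that add atoms: 2,2-dimethoxypropane, COC(C)(C)OC
Why: Acid-catalysed transacetalisation of the 1,3-diol gives the six-membered isopropylidene acetal, which masks both hydroxyls for the oxidation and titanium steps.

**Step 10**
Reactants: 12 (5S,6S)-2,2,4,4-tetramethyl-5-{[(5S)-5-methylcyclopent-1-en-1-yl]methyl}-6-(prop-2-en-1-yl)-1,3-dioxane
Product: 13 1-[(4S,5S)-2,2,6,6-tetramethyl-5-{[(5S)-5-methylcyclopent-1-en-1-yl]methyl}-1,3-dioxan-4-yl]propan-2-one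
Conditions: PdCl2 (10 mol %), CuCl, O2 (1 atm), DMF/H2O 7:1, rt
Reagents that add atoms: water, O
Why: Tsuji–Wacker oxidation (Markovnikov hydroxypalladation, then β-hydride elimination) should convert the terminal monosubstituted alkene into the methyl ketone, while the hindered trisubstituted ring alkene does not react.

**Step 11**
Reactants: 13 1-[(4S,5S)-2,2,6,6-tetramethyl-5-{[(5S)-5-methylcyclopent-1-en-1-yl]methyl}-1,3-dioxan-4-yl]propan-2-one
Product: 15 (1S,2S,3S)-2-{[(5S,6S)-6-(2-hydroxypropyl)-2,2,4,4-tetramethyl-1,3-dioxan-5-yl]methyl}-3-methylcyclopentan-1-ol (epimers at the hydroxypropyl carbinol), via bis(9-BBN) adduct 14 (not isolated)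
Conditions: 9-BBN (3 equiv), THF, 0 → 65 °C; then NaOH, H2O2, 0 °C → rt
Reagents that add atoms: hydrogen peroxide, OO
Why: Syn hydroboration of the trisubstituted cyclopentene places boron on the unsubstituted carbon and delivers hydrogen to the side-chain-bearing carbon (future C3a) from the face anti to the adjacent methyl group, which should make the methyl and the CH2 arm cis; oxidation proceeds with retention, and the ketone is reduced to a carbinol that step 12 re-oxidises.

**Step 12**
Reactants: 15 (1S,2S,3S)-2-{[(5S,6S)-6-(2-hydroxypropyl)-2,2,4,4-tetramethyl-1,3-dioxan-5-yl]methyl}-3-methylcyclopentan-1-ol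
Product: 16 (2S,3S)-3-methyl-2-{[(5S,6S)-2,2,4,4-tetramethyl-6-(2-oxopropyl)-1,3-dioxan-5-yl]methyl}cyclopentan-1-one
Conditions: Dess–Martin periodinane, NaHCO3, CH2Cl2, 0 °C → rt
Reagents that add atoms: none
Why: Buffered Dess–Martin oxidation of both secondary alcohols should give the 1,7-diketone without epimerising the cis-configured centre α to the cyclopentanone.

**Step 13**
Reactants: 16 (2S,3S)-3-methyl-2-{[(5S,6S)-2,2,4,4-tetramethyl-6-(2-oxopropyl)-1,3-dioxan-5-yl]methyl}cyclopentan-1-one
Product: 17 isopropylidene acetal of 18 (1,3-dioxane spanning O-6 and the side-chain carbinol oxygen of the (3S,3aS,5S,6S)-octahydroazulene)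
Conditions: TiCl3(DME)1.5, Zn–Cu, DME, reflux; 16 added slowly (high dilution)
Reagents that add atoms: none
Why: Intramolecular McMurry coupling: low-valent titanium joins the two ketyl carbons to a seven-membered titanium pinacolate and deoxygenates it at reflux to the tetrasubstituted alkene, whose position is fixed by the two carbonyl carbons.

**Step 14**
Reactants: 17 isopropylidene acetal of 18
Product: 18 (3S,3aS,5S,6S)-5-(2-hydroxypropan-2-yl)-3,8-dimethyl-1,2,3,3a,4,5,6,7-octahydroazulen-6-ol
Conditions: AcOH/THF/H2O 3:1:1, 40 °C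
Reagents that add atoms: none
Why: Mild acid hydrolysis of the strained tetramethyl-1,3-dioxane should free the diol without migration of the tetrasubstituted alkene.

**Step 15**
Reactants: 18 (3S,3aS,5S,6S)-5-(2-hydroxypropan-2-yl)-3,8-dimethyl-1,2,3,3a,4,5,6,7-octahydroazulen-6-ol
Product: 19 (3S,3aS,5S,6S)-5-(2-hydroxypropan-2-yl)-3,8-dimethyl-1,2,3,3a,4,5,6,7-octahydroazulen-6-yl prop-2-enoate
Conditions: CH2=CHCOCl, Et3N, DMAP (cat.), CH2Cl2, −20 → 0 °C
Reagents that add atoms: acryloyl chloride, C=CC(=O)Cl
Why: Acylation should occur only at the secondary alcohol, because the tertiary carbinol is too hindered under these conditions.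

**Step 16**
Reactants: 19 (3S,3aS,5S,6S)-5-(2-hydroxypropan-2-yl)-3,8-dimethyl-1,2,3,3a,4,5,6,7-octahydroazulen-6-yl prop-2-enoate; 20 4-iodo-2-methoxyphenol
Product: 21 (3S,3aS,5S,6S)-5-(2-hydroxypropan-2-yl)-3,8-dimethyl-1,2,3,3a,4,5,6,7-octahydroazulen-6-yl (2E)-3-(4-hydroxy-3-methoxyphenyl)prop-2-enoate
Conditions: Pd(OAc)2 (5 mol %), P(o-tol)3 (12 mol %), Et3N, MeCN, 80 °C
Reagents that add atoms: none
Why: Pd(0) formed in situ inserts into the C4–I bond of 20, the arylpalladium iodide coordinates the monosubstituted acrylate alkene of 19 and adds syn with the aryl group going to the unsubstituted β-carbon, and syn β-hydride elimination from the rotamer with aryl and ester anti releases the (E)-cinnamate while Et3N regenerates Pd(0). The closest known reaction type is the Mizoroki–Heck arylation of acrylate esters with unprotected iodophenols. No ring is closed and no stereocentre is formed; the only stereochemical element is the alkene geometry, fixed as E by the elimination step. The step needs chemoselectivity for the acrylate over the ring alkene, and the substrate secures it because the C8=C8a alkene is tetrasubstituted and cannot undergo carbopalladation. Regioselectivity for the terminal carbon follows from the polarisation of the enoate, and the free phenol, the tertiary alcohol and the four stereocentres (none α to a carbonyl) should be inert.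

**Compound list**

1 | ethyl (3R)-4-chloro-3-hydroxybutanoate | CCOC(=O)C[C@@H](O)CCl | starting material
2 | ethyl 2-[(2R)-oxiran-2-yl]acetate | CCOC(=O)C[C@@H]1CO1 | intermediate
3 | ethyl (3S)-3-hydroxyhex-5-enoate | CCOC(=O)C[C@@H](O)CC=C | intermediate
4 | (3S)-3,7-dimethyloct-6-enal [(S)-citronellal] | O=CC[C@@H](C)CCC=C(C)C | starting material
5 | (3S)-3,7-dimethyl-2-methylideneoct-6-enal | O=CC(=C)[C@@H](C)CCC=C(C)C | intermediate
6 | (5S)-5-methylcyclopent-1-ene-1-carbaldehyde | O=CC1=CCC[C@@H]1C | intermediate
7 | [(5S)-5-methylcyclopent-1-en-1-yl]methanol | OCC1=CCC[C@@H]1C | intermediate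
8 | (5S)-1-(bromomethyl)-5-methylcyclopent-1-ene | BrCC1=CCC[C@@H]1C | intermediate
9 | dilithium alkoxide–enolate of 3 | CCOC(O[Li])=C[C@@H](O[Li])CC=C | intermediate (not isolated)
10 | ethyl (2S,3S)-3-hydroxy-2-{[(5S)-5-methylcyclopent-1-en-1-yl]methyl}hex-5-enoate | CCOC(=O)[C@@H](CC1=CCC[C@@H]1C)[C@@H](O)CC=C | intermediate
11 | (3S,4S)-2-methyl-3-{[(5S)-5-methylcyclopent-1-en-1-yl]methyl}hept-6-ene-2,4-diol | CC(C)(O)[C@@H](CC1=CCC[C@@H]1C)[C@@H](O)CC=C | intermediate
12 | (5S,6S)-2,2,4,4-tetramethyl-5-{[(5S)-5-methylcyclopent-1-en-1-yl]methyl}-6-(prop-2-en-1-yl)-1,3-dioxane | CC1(C)O[C@@H](CC=C)[C@H](CC2=CCC[C@@H]2C)C(C)(C)O1 | intermediate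
13 | 1-[(4S,5S)-2,2,6,6-tetramethyl-5-{[(5S)-5-methylcyclopent-1-en-1-yl]methyl}-1,3-dioxan-4-yl]propan-2-one | CC1(C)O[C@@H](CC(C)=O)[C@H](CC2=CCC[C@@H]2C)C(C)(C)O1 | intermediate
14 | bis(9-BBN) adduct (C-boryl on the cyclopentane, O-boryl on the side-chain carbinol) | CC1(C)O[C@@H](CC(C)OB2C3CCCC2CCC3)[C@H](C[C@H]2[C@@H](C)CC[C@@H]2B2C3CCCC2CCC3)C(C)(C)O1 | intermediate (not isolated)
15 | (1S,2S,3S)-2-{[(5S,6S)-6-(2-hydroxypropyl)-2,2,4,4-tetramethyl-1,3-dioxan-5-yl]methyl}-3-methylcyclopentan-1-ol | CC1(C)O[C@@H](CC(C)O)[C@H](C[C@H]2[C@@H](C)CC[C@@H]2O)C(C)(C)O1 | intermediate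
16 | (2S,3S)-3-methyl-2-{[(5S,6S)-2,2,4,4-tetramethyl-6-(2-oxopropyl)-1,3-dioxan-5-yl]methyl}cyclopentan-1-one | CC1(C)O[C@@H](CC(C)=O)[C@H](C[C@H]2[C@@H](C)CCC2=O)C(C)(C)O1 | intermediate
17 | isopropylidene acetal of 18 | CC1(C)O[C@H]2CC(C)=C3CC[C@H](C)[C@@H]3C[C@@H]2C(C)(C)O1 | intermediate
18 | (3S,3aS,5S,6S)-5-(2-hydroxypropan-2-yl)-3,8-dimethyl-1,2,3,3a,4,5,6,7-octahydroazulen-6-ol | O[C@H]1CC(C)=C2CC[C@H](C)[C@@H]2C[C@@H]1C(C)(C)O | intermediate
19 | (3S,3aS,5S,6S)-5-(2-hydroxypropan-2-yl)-3,8-dimethyl-1,2,3,3a,4,5,6,7-octahydroazulen-6-yl prop-2-enoate | C=CC(=O)O[C@H]1CC(C)=C2CC[C@H](C)[C@@H]2C[C@@H]1C(C)(C)O | intermediate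
20 | 4-iodo-2-methoxyphenol | COc1cc(I)ccc1O | starting material
21 | (3S,3aS,5S,6S)-5-(2-hydroxypropan-2-yl)-3,8-dimethyl-1,2,3,3a,4,5,6,7-octahydroazulen-6-yl (2E)-3-(4-hydroxy-3-methoxyphenyl)prop-2-enoate | COc1cc(/C=C/C(=O)O[C@H]2CC(C)=C3CC[C@H](C)[C@@H]3C[C@@H]2C(C)(C)O)ccc1O | target

**Step count**

Total: 16 steps. Longest linear sequence: 14 steps (steps 3–6, then 7–16).

**Steps most likely to fail**

Step 13 (McMurry coupling). What may go wrong: epimerisation of the cis-configured centre α to the cyclopentanone through titanium enolates; Lewis-acid aldolisation of the 1,7-diketone; loss of the β-acetal oxygen at the ketyl stage; intermolecular coupling. The fallback sets out from 16 and returns at 17. Both ketones would be methylenated under non-basic Lombardo–Takai conditions (Zn, CH2Br2, TiCl4) to give the bis-methylidene compound F1. Ring-closing metathesis of F1 (Hoveyda–Grubbs II or Stewart–Grubbs catalyst, toluene, 80 °C) would then form the tetrasubstituted alkene and give 17.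

Step 11 (hydroboration/oxidation). What may go wrong: insufficient facial discrimination by the single allylic methyl group, and slow addition of 9-BBN to the hindered trisubstituted alkene. The fallback sets out from 13 and returns at 16, replacing substrate control by reagent control and hydroxyl direction. Shi epoxidation, with the ketone-catalyst enantiomer that reinforces attack anti to the ring methyl, would give the epoxy ketone F2. Titanium(III)-mediated isomerisation (Cp2TiCl from Cp2TiCl2 and Mn) would open it to the exocyclic allylic alcohol F3. Hydroxyl-directed hydrogenation ([Rh(nbd)(dppb)]BF4, H2) would deliver hydrogen syn to the carbinol and give the hydroxy ketone F4. Dess–Martin oxidation as in step 12 would then give 16.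

Step 10 (Wacker oxidation). What may go wrong: cleavage of the acid-labile acetal under the HCl/CuCl2 medium, partial aldehyde formation through coordination of palladium by the homoallylic oxygen, and alkene migration. The fallback sets out from 12 and returns at 15. Oxymercuration with one equivalent of Hg(OAc)2 in THF/H2O at 0 °C would give the organomercurial acetate F5, which is not isolated. Reductive demercuration with NaBH4/NaOH would give the secondary alcohol F6. F6 would then be taken through the 9-BBN/H2O2 sequence of step 11, through the same borane 14, to give 15.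

**Further compounds**

F1 | step 13 | (5S,6S)-2,2,4,4-tetramethyl-5-{[(1S,2S)-2-methyl-5-methylidenecyclopentyl]methyl}-6-(2-methylprop-2-en-1-yl)-1,3-dioxane | CC1(C)O[C@@H](CC(C)=C)[C@H](C[C@H]2[C@@H](C)CCC2=C)C(C)(C)O1
F2 | step 11 | epoxide of 13 with the oxirane on the ring face anti to the methyl group | CC1(C)O[C@@H](CC(C)=O)[C@H](C[C@]23O[C@H]2CC[C@@H]3C)C(C)(C)O1
F3 | step 11 | 1-[(4S,5S)-5-{[(2S,5S)-2-hydroxy-5-methylcyclopentylidene]methyl}-2,2,6,6-tetramethyl-1,3-dioxan-4-yl]propan-2-one | CC1(C)O[C@@H](CC(C)=O)[C@H](C=C2[C@@H](O)CC[C@@H]2C)C(C)(C)O1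
F4 | step 11 | 1-[(4S,5S)-5-{[(1S,2S,5S)-2-hydroxy-5-methylcyclopentyl]methyl}-2,2,6,6-tetramethyl-1,3-dioxan-4-yl]propan-2-one | CC1(C)O[C@@H](CC(C)=O)[C@H](C[C@H]2[C@@H](C)CC[C@@H]2O)C(C)(C)O1
F5 | step 10 | acetoxymercurio carbinol from oxymercuration of 12 | CC1(C)O[C@@H](CC(O)C[Hg]OC(C)=O)[C@H](CC2=CCC[C@@H]2C)C(C)(C)O1
F6 | step 10 | 1-[(4S,5S)-2,2,6,6-tetramethyl-5-{[(5S)-5-methylcyclopent-1-en-1-yl]methyl}-1,3-dioxan-4-yl]propan-2-ol | CC1(C)O[C@@H](CC(C)O)[C@H](CC2=CCC[C@@H]2C)C(C)(C)O1
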